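**Retrosynthetic overview**

1. Target ⇒ (lipase hydrolysis of an ethyl ester, then O‑acetylation) the free tertiary alcohol as its ethyl ester.
2. Enabling feature: in the cyclopentenyl ring (C1 = quaternary carbon with O and the carboxyheptyl chain, C2=C3, C4 = ketone, C5 = CH with the pentenyl chain) the atoms O=C4–C3=C2–C1–O are a masked 2,5‑disubstituted furan (ketone O = furan O, C1–O from water) and C5 is its carbinol carbon. The ring is therefore the retron of an oxa‑Piancatelli rearrangement, whose 4π electrocyclisation forms C1–C5 and sets both stereocentres at once.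
3. Furylcarbinol ⇒ Negishi sp2–sp3 coupling of a 5‑bromo‑2‑furylcarbinol with the zinc reagent of ethyl 8‑bromooctanoate; bromofurylcarbinol ⇒ 5‑bromo‑2‑furyllithium + (Z)‑hex‑3‑enal.
4. Ring order: the furan ring is bought (2‑bromofuran) and is consumed when the only ring of the target, the cyclopentenone, is closed in step 4.

Key step: step 4

The chiral acid is used as the antipode that turns the conrotation toward the (1S,5R) product.

**Route**

Step 1
Reactants: 1 (Z)-hex-3-en-1-ol
Product: 2 (Z)-hex-3-enal
Conditions: Dess–Martin periodinane, CH2Cl2, 0 °C to 25 °C; filtered through NaHCO3/MgSO4, solution used at once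
Reagents that add atoms: none
Why: Dess–Martin oxidation of a primary alcohol stops at the aldehyde under mild, non‑aqueous conditions, so the Z‑alkene should stay out of conjugation if the solution is used immediately.

Step 2
Reactants: 3 2-bromofuran; 2 (Z)-hex-3-enal
Product: 5 (Z)-1-(5-bromofuran-2-yl)hex-3-en-1-ol (racemic), via 5-bromofuran-2-yllithium 4 (not isolated)
Conditions: LiN(iPr)2, THF, −78 °C; then 2, −78 °C; H2O
Reagents that add atoms: none
Why: Deprotonation of 2‑bromofuran by LiN(iPr)2 at its free α‑position at −78 °C followed by 1,2‑addition of the heteroaryllithium to the aldehyde should outrun α‑deprotonation of the aldehyde; the carbinol centre is formed as a racemate, which is harmless because step 4 erases it.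

Step 3
Reactants: 5 (Z)-1-(5-bromofuran-2-yl)hex-3-en-1-ol; 6 ethyl 8-bromooctanoate
Product: 8 ethyl 8-{5-[(Z)-1-hydroxyhex-3-en-1-yl]furan-2-yl}octanoate (racemic), via (8-ethoxy-8-oxooctyl)zinc bromide 7 (not isolated)
Conditions: 6, Zn dust, I2 (5 mol%), DMA, 80 °C; then 5, Pd(OAc)2 (2 mol%), 2-dicyclohexylphosphino-2',6'-dimethoxybiphenyl (4 mol%), THF, 25 °C (2 equiv of 7)
Reagents that add atoms: none
Why: Negishi sp2–sp3 cross‑coupling, in which zinc insertion into the primary bromide gives an ester‑tolerant alkylzinc bromide that should couple with the 2‑bromofuran under palladium/biarylphosphine catalysis, conditions that tolerate a free hydroxyl group and leave the Z‑alkene untouched.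

Step 4
Reactants: 8 ethyl 8-{5-[(Z)-1-hydroxyhex-3-en-1-yl]furan-2-yl}octanoate
Product: 12 ethyl 8-[(1S,5R)-1-hydroxy-4-oxo-5-[(Z)-pent-2-en-1-yl]cyclopent-2-en-1-yl]octanoate, via furfuryl cation 9 (not isolated), via dihydrofuran hemiketal 10 (not isolated), via dihydroxypentadienyl cation 11 (not isolated)
Conditions: 3,3'-bis(2,4,6-triisopropylphenyl)-1,1'-binaphthyl-2,2'-diyl N-triflylphosphoramide (10 mol%, the antipode that gives the (1S,5R) enone), H2O (10 equiv), CHCl3, 50 °C
Reagents that add atoms: water, O
Why: Proposed new method: the chiral acid should ionise either enantiomer of the carbinol to the same furfuryl cation 9, water should add at the alkyl‑bearing furan carbon to give hemiketal 10, and ring opening should give the 1,4‑dihydroxypentadienyl cation 11 as a hydrogen‑bonded ion pair with the chiral phosphoramide anion, after which electrocyclisation and proton loss give the enone; the closest known reactions are the racemic oxa‑Piancatelli rearrangement of 5‑alkyl‑2‑furylcarbinols with water and the chiral‑phosphoric‑acid‑catalysed enantioselective aza‑Piancatelli rearrangement with anilines, which have not been combined for water as nucleophile and a fully substituted terminus. The cyclopentenone ring is closed by a thermal 4π‑conrotatory electrocyclisation of 11 (the Nazarov mode of closure) that joins the former carbinol carbon, now C5, to the former chain‑bearing furan carbon, now C1. The relative configuration follows from the geometry of 11 and conrotation: the central C=C bond is cis because it comes from the furan ring, the pentenyl group and the hydroxyl both sit on outward positions of the U‑shaped cation (the hydroxyl because its O–H is bound to the anion at the open periphery), and outward groups emerge trans, which places O trans and the carboxyalkyl chain cis to the pentenyl group. The absolute configuration (1S,5R) is decided by the sense of conrotation, which the chiral anion held at the two O–H groups should control. The step needs the nucleophilic terminus to be the carbinol carbon and not the first CH2 of the ester chain, which the furan guarantees because only the carbon that lost its hydroxyl becomes the enol terminus of the ring‑opened cation, and it needs capture of 9 by water to outrun loss of a proton from its allylic CH2, which the wet medium and the weakly basic counter‑anion favour.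

Step 5
Reactants: 12 ethyl 8-[(1S,5R)-1-hydroxy-4-oxo-5-[(Z)-pent-2-en-1-yl]cyclopent-2-en-1-yl]octanoate
Product: 13 ethyl 8-[(1S,5R)-1-acetoxy-4-oxo-5-[(Z)-pent-2-en-1-yl]cyclopent-2-en-1-yl]octanoate
Conditions: Ac2O, Sc(OTf)3 (2 mol%), MeCN, −20 °C
Reagents that add atoms: acetic anhydride, CC(=O)OC(C)=O
Why: Sc(OTf)3‑catalysed acylation with Ac2O should acetylate the hindered tertiary alcohol at low temperature without base, which avoids retro‑aldol opening and enolisation at C5, while ionisation of the C1–O bond is disfavoured by the adjacent enone, so both stereocentres stay untouched.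

Step 6
Reactants: 13 ethyl 8-[(1S,5R)-1-acetoxy-4-oxo-5-[(Z)-pent-2-en-1-yl]cyclopent-2-en-1-yl]octanoate
Product: 14 8-[(1S,5R)-1-acetoxy-4-oxo-5-[(Z)-pent-2-en-1-yl]cyclopent-2-en-1-yl]octanoic acid
Conditions: Candida antarctica lipase B (immobilised), NaH2PO4/Na2HPO4 buffer pH 7.0, acetone co‑solvent, 30 °C
Reagents that add atoms: water, O
Why: Lipase‑catalysed ester hydrolysis at pH 7 should cleave the unhindered primary ethyl ester of the fatty‑acid‑like chain while the tertiary acetate is not accepted by the enzyme, and the neutral medium avoids β‑elimination of acetate and epimerisation at C5, as in the enzymatic unmasking of base‑sensitive prostaglandin esters.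

**Compound list**

1 | (Z)-hex-3-en-1-ol | CC/C=C\CCO | starting material
2 | (Z)-hex-3-enal | CC/C=C\CC=O | intermediate
3 | 2-bromofuran | Brc1ccco1 | starting material
4 | 5-bromofuran-2-yllithium (formed in the flask) | [Li]c1ccc(Br)o1 | intermediate
5 | (Z)-1-(5-bromofuran-2-yl)hex-3-en-1-ol, racemic at the carbinol carbon | CC/C=C\CC(O)c1ccc(Br)o1 | intermediate
6 | ethyl 8-bromooctanoate | CCOC(=O)CCCCCCCBr | starting material
7 | (8-ethoxy-8-oxooctyl)zinc bromide (formed in the flask) | CCOC(=O)CCCCCCC[Zn]Br | intermediate
8 | ethyl 8-{5-[(Z)-1-hydroxyhex-3-en-1-yl]furan-2-yl}octanoate, racemic at the carbinol carbon | CC/C=C\CC(O)c1ccc(CCCCCCCC(=O)OCC)o1 | intermediate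
9 | furfuryl cation, (Z)-1-[5-(8-ethoxy-8-oxooctyl)furan-2-yl]hex-3-en-1-ylium (formed in the flask) | CC/C=C\C[CH+]c1ccc(CCCCCCCC(=O)OCC)o1 | intermediate
10 | dihydrofuran hemiketal, ethyl 8-{2-hydroxy-5-[(Z)-hex-3-en-1-ylidene]-2,5-dihydrofuran-2-yl}octanoate, exocyclic chain cis to the ring oxygen, hemiketal carbon racemic (formed in the flask) | CC/C=C\C/C=C1\OC(O)(CCCCCCCC(=O)OCC)C=C1 | intermediate
11 | dihydroxypentadienyl cation, O‑protonated ethyl (10Z,12Z,15Z)-12-hydroxy-9-oxooctadeca-10,12,15-trienoate, ion pair with the catalyst anion (formed in the flask) | CC/C=C\C/C=C(O)/C=C\C(=[OH+])CCCCCCCC(=O)OCC | intermediate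
12 | ethyl 8-[(1S,5R)-1-hydroxy-4-oxo-5-[(Z)-pent-2-en-1-yl]cyclopent-2-en-1-yl]octanoate | CC/C=C\C[C@H]1C(=O)C=C[C@]1(CCCCCCCC(=O)OCC)O | intermediate
13 | ethyl 8-[(1S,5R)-1-acetoxy-4-oxo-5-[(Z)-pent-2-en-1-yl]cyclopent-2-en-1-yl]octanoate | CC/C=C\C[C@H]1C(=O)C=C[C@]1(CCCCCCCC(=O)OCC)OC(C)=O | intermediate
14 | 8-[(1S,5R)-1-acetoxy-4-oxo-5-[(Z)-pent-2-en-1-yl]cyclopent-2-en-1-yl]octanoic acid | CC/C=C\C[C@H]1C(=O)C=C[C@]1(CCCCCCCC(=O)O)OC(C)=O | target

**Summary**

Total step count: 6. Longest linear sequence: 6 steps (1 → 2 → 5 → 8 → 12 → 13 → 14).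

Steps most likely to fail:

Step 4. What may go wrong: insufficient control of the sense of conrotation by the chiral anion in the wet medium, or loss of a proton from cation 9 to a furyl diene in place of capture by water. Fallback: from 8, the known racemic oxa‑Piancatelli rearrangement with Dy(OTf)3 (10 mol%) in tert‑butanol/water at 80 °C should give the trans product as a racemate, that is 12 together with its mirror image, ethyl 8-[(1R,5S)-1-hydroxy-4-oxo-5-[(Z)-pent-2-en-1-yl]cyclopent-2-en-1-yl]octanoate F1. Resolution by preparative chromatography on a chiral stationary phase (amylose tris(3,5-dimethylphenylcarbamate), supercritical CO2/methanol) returns to the route at 12.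

Step 2. What may go wrong: isomerisation of the β,γ‑unsaturated aldehyde 2 into conjugation, or its deprotonation by 4, in place of carbonyl addition. Fallback: the polarity of the union is reversed. From 3, lithiation as in step 2 and quenching of 4 with DMF gives 5-bromofuran-2-carbaldehyde F2. (Z)-1-Chloropent-2-ene F3, made from purchased (Z)-pent-2-en-1-ol with PPh3 in CCl4 (Appel chlorination, no allylic shift), is converted with activated barium (zerovalent barium from BaI2 and lithium biphenylide, THF, −78 °C) into (Z)-pent-2-en-1-ylbarium chloride F4. Allylbarium reagents add to aldehydes through the α‑carbon with retention of the alkene geometry, so F4 and F2 at −78 °C, where the C–Br bond is not touched, should give 5, and the route is rejoined there.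

Step 6. What may go wrong: cleavage or β‑elimination of the tertiary acetate, or epimerisation at C5, while the ethyl ester is hydrolysed. Fallback: the order of the last two operations is exchanged so that no hydrolysis is asked of the acetate. From 12, the same lipase hydrolysis gives 8-[(1S,5R)-1-hydroxy-4-oxo-5-[(Z)-pent-2-en-1-yl]cyclopent-2-en-1-yl]octanoic acid F5. Excess Ac2O with Sc(OTf)3 (MeCN, −20 °C) then acetylates the tertiary alcohol and converts the carboxyl group into the mixed anhydride, acetic 8-[(1S,5R)-1-acetoxy-4-oxo-5-[(Z)-pent-2-en-1-yl]cyclopent-2-en-1-yl]octanoic anhydride F6, which is hydrolysed with water/THF during work‑up to give 14.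

**Further compounds**

F1 | step 4 | ethyl 8-[(1R,5S)-1-hydroxy-4-oxo-5-[(Z)-pent-2-en-1-yl]cyclopent-2-en-1-yl]octanoate | CC/C=C\C[C@@H]1C(=O)C=C[C@@]1(CCCCCCCC(=O)OCC)O
F2 | step 2 | 5-bromofuran-2-carbaldehyde | O=Cc1ccc(Br)o1
F3 | step 2 | (Z)-1-chloropent-2-ene | CC/C=C\CCl
F4 | step 2 | (Z)-pent-2-en-1-ylbarium chloride | CC/C=C\C[Ba]Cl
F5 | step 6 | 8-[(1S,5R)-1-hydroxy-4-oxo-5-[(Z)-pent-2-en-1-yl]cyclopent-2-en-1-yl]octanoic acid | CC/C=C\C[C@H]1C(=O)C=C[C@]1(CCCCCCCC(=O)O)O
F6 | step 6 | acetic 8-[(1S,5R)-1-acetoxy-4-oxo-5-[(Z)-pent-2-en-1-yl]cyclopent-2-en-1-yl]octanoic anhydride | CC/C=C\C[C@H]1C(=O)C=C[C@]1(CCCCCCCC(=O)OC(C)=O)OC(C)=O
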